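**Retrosynthetic overview**

1. Target 18 ⇐ 17 ⇐ 16: MOM removal, then Fremy para-oxidation of a ring D phenol to the quinone.
2. 16 ⇐ 15: Pd-catalysed decarboxylative dehydrogenation aromatises a cyclohexenone.
3. 15 ⇐ 13 (key step): one Michael/aldol-condensation operation builds ring D from acyclic carbons and closes the 18-membered ring through the same new C–C bond.
4. 13 ⇐ 8 + 10: phenol alkylation with allyl 2-chloroacetoacetate, then oxidation and C2-Wittig to the enal.
5. 8 ⇐ 1 + 3 + 5: Ullmann ether (A–O–B) and Wittig/H2 (B–CH2CH2–C). Rings A, B, C are bought; ring D and the macrocycle form together in step 9; ring D becomes aromatic in step 10 and a quinone in step 11.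

Assumption: the target SMILES has no stereocentre, so the structure is achiral and is made as drawn; olefin isomers and stereocentres in 7 and 10–15 arise as mixtures and are erased by step 10.

Ring D numbering used below: C1 = acetyl C=O carbon, C2 = carbon bearing the ring C oxygen, C3 = carbon bearing the CH2CH2–ring A chain, C4, C5 = former CHO carbon, C6 = former acetyl CH3.

**Route**

Step 1
Reactants: 1 3-bromo-4-hydroxybenzaldehyde
Product: 2 3-bromo-4-(methoxymethoxy)benzaldehyde
Conditions: MOMCl, K2CO3, acetone, 0 °C → rt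
Reagents that add atoms: chloromethyl methyl ether, COCCl
Why: Williamson O-alkylation of the acidic p-formylphenoxide gives a MOM acetal that survives base, H2, Pd(0) and Fremy's salt and leaves with mild acid at the end.

Step 2
Reactants: 2 3-bromo-4-(methoxymethoxy)benzaldehyde; 3 3-(4-hydroxyphenyl)propan-1-ol
Product: 4 3-[4-(3-hydroxypropyl)phenoxy]-4-(methoxymethoxy)benzaldehyde
Conditions: CuI (10 mol %), N,N-dimethylglycine·HCl (30 mol %), Cs2CO3, 1,4-dioxane, 90 °C
Reagents that add atoms: none
Why: Ullmann diaryl ether coupling (Cu(I)/amino acid ligand) arylates the phenoxide only, with the aliphatic alcohol and the aldehyde as spectators.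

Step 3
Reactants: 5 3-hydroxybenzyl alcohol
Product: 6 (3-hydroxybenzyl)triphenylphosphonium bromide
Conditions: PPh3·HBr, MeCN, reflux
Reagents that add atoms: triphenylphosphine hydrobromide, [Br-].[PH+](c1ccccc1)(c1ccccc1)c1ccccc1
Why: acid-mediated substitution of the benzylic alcohol by PPh3 gives the Wittig salt directly and leaves the phenol free.

Step 4
Reactants: 4 3-[4-(3-hydroxypropyl)phenoxy]-4-(methoxymethoxy)benzaldehyde; 6 (3-hydroxybenzyl)triphenylphosphonium bromide
Product: 7 3-[2-{3-[4-(3-hydroxypropyl)phenoxy]-4-(methoxymethoxy)phenyl}ethenyl]phenol (E/Z mixture)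
Conditions: t-BuOK (3.5 equiv), THF, 0 °C → rt
Reagents that add atoms: none
Why: Wittig olefination with excess base carrying the two OH groups as alkoxides; the E/Z ratio does not matter because the alkene is reduced next.

Step 5
Reactants: 7 3-[2-{3-[4-(3-hydroxypropyl)phenoxy]-4-(methoxymethoxy)phenyl}ethenyl]phenol
Product: 8 3-[2-{3-[4-(3-hydroxypropyl)phenoxy]-4-(methoxymethoxy)phenyl}ethyl]phenol
Conditions: H2 (1 atm), 10% Pd/C, EtOAc/EtOH, rt
Reagents that add atoms: none
Why: catalytic hydrogenation of the stilbene C=C; the MOM acetal and aryl ethers carry no hydrogenolysable benzylic C–O bond.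

Step 6
Reactants: 9 allyl acetoacetate
Product: 10 allyl 2-chloro-3-oxobutanoate (racemic)
Conditions: SO2Cl2 (1.0 equiv), CH2Cl2, 0 °C
Reagents that add atoms: sulfuryl chloride, ClS(Cl)(=O)=O
Why: electrophilic α-chlorination of the β-keto ester enol, which at 0 °C is much faster than addition to the allyl C=C.

Step 7
Reactants: 8 3-[2-{3-[4-(3-hydroxypropyl)phenoxy]-4-(methoxymethoxy)phenyl}ethyl]phenol; 10 allyl 2-chloro-3-oxobutanoate
Product: 11 allyl 2-{3-[2-{3-[4-(3-hydroxypropyl)phenoxy]-4-(methoxymethoxy)phenyl}ethyl]phenoxy}-3-oxobutanoate (racemic)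
Conditions: K2CO3, acetone, rt
Reagents that add atoms: none
Why: Williamson-type SN2 displacement of the doubly activated α-chloride by the phenoxide; the aliphatic alcohol is not deprotonated by carbonate.

Step 8
Reactants: 11 allyl 2-{3-[2-{3-[4-(3-hydroxypropyl)phenoxy]-4-(methoxymethoxy)phenyl}ethyl]phenoxy}-3-oxobutanoate
Product: 13 allyl 2-{3-[2-{4-(methoxymethoxy)-3-[4-((E)-5-oxopent-3-enyl)phenoxy]phenyl}ethyl]phenoxy}-3-oxobutanoate, via allyl 2-{3-[2-{4-(methoxymethoxy)-3-[4-(3-oxopropyl)phenoxy]phenyl}ethyl]phenoxy}-3-oxobutanoate 12 (not isolated)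
Conditions: Dess–Martin periodinane, CH2Cl2, 0 °C → rt; then Ph3P=CHCHO (2.5 equiv), rt
Reagents that add atoms: (triphenylphosphoranylidene)acetaldehyde, O=CC=P(c1ccccc1)(c1ccccc1)c1ccccc1
Why: Dess–Martin oxidation followed in the same flask by Wittig reaction with the stabilised formyl ylide, which is E-selective and ignores the ketone and ester; the acetic acid from the oxidant keeps the keto ester un-ionised, so the Michael reaction cannot start early.

Step 9
Reactants: 13 allyl 2-{3-[2-{4-(methoxymethoxy)-3-[4-((E)-5-oxopent-3-enyl)phenoxy]phenyl}ethyl]phenoxy}-3-oxobutanoate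
Product: 15 macrocyclic allyl 1-aryloxy-2-oxocyclohex-3-ene-1-carboxylate (ring D: C1=O, C5=C6; C2 carries the ring C oxygen and CO2allyl; C3 carries the CH2CH2–ring A chain; fused through C2–C3 to the 18-membered ring; racemic diastereomer mixture), via 18-membered keto-aldehyde Michael adduct 14 (not isolated)
Conditions: pyrrolidine (0.5 equiv), PhCO2H (0.5 equiv), toluene, 50 °C, 13 added by syringe pump over 12 h, final 2 mM
Reagents that add atoms: none
Why: Proposed new method: the enal is activated as its iminium ion and the α-aryloxy-β-keto ester, whose only acidic carbon is C2, adds to the enal β-carbon C3 (Michael addition, closing the 18-membered ring), after which the methyl ketone condenses with the liberated aldehyde (C6→C5, the only six-membered aldol mode) to close ring D; the closest known reaction is the amine-catalysed Michael/aldol-condensation (Robinson-type) annulation of β-keto esters with enals to cyclohexenones, here run intramolecularly at high dilution, and the two new stereocentres are of no consequence.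

Step 10
Reactants: 15 macrocyclic allyl 1-aryloxy-2-oxocyclohex-3-ene-1-carboxylate
Product: 16 ring B O-MOM macrocyclic phenol (ring D = 2-aryloxy-3-alkylphenol, OH on C1)
Conditions: Pd(OAc)2 (10 mol %), dppe (10 mol %), MeCN, 80 °C
Reagents that add atoms: none
Why: Tsuji decarboxylation–dehydrogenation of an allyl β-keto ester: the π-allyl-Pd enolate formed after CO2 loss undergoes β-hydride elimination from C3, and the resulting cyclohexadienone tautomerises to the phenol, erasing both stereocentres.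

Step 11
Reactants: 16 ring B O-MOM macrocyclic phenol
Product: 17 ring B O-MOM marchantinquinone
Conditions: (KSO3)2NO (2.5 equiv), KH2PO4, acetone/H2O, rt
Reagents that add atoms: Fremy's salt (potassium nitrosodisulfonate), [K+].[K+].[O]N(S(=O)(=O)[O-])S(=O)(=O)[O-]
Why: Teuber oxidation: the phenoxyl radical is trapped at the free para position C4 to give the p-quinone, while the only other phenol (ring B) is masked.

Step 12
Reactants: 17 ring B O-MOM marchantinquinone
Product: 18 marchantinquinone
Conditions: TFA/CH2Cl2 (1:4), 0 °C → rt; aqueous work-up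
Reagents that add atoms: none
Why: acidolysis of the MOM acetal; the quinone and diaryl ethers are acid-stable and the product has no stereocentre to set.

**Compound list**

1 | 3-bromo-4-hydroxybenzaldehyde | O=Cc1ccc(O)c(Br)c1 | starting material
2 | 3-bromo-4-(methoxymethoxy)benzaldehyde | O=Cc1ccc(OCOC)c(Br)c1 | intermediate
3 | 3-(4-hydroxyphenyl)propan-1-ol | OCCCc1ccc(O)cc1 | starting material
4 | 3-[4-(3-hydroxypropyl)phenoxy]-4-(methoxymethoxy)benzaldehyde | O=Cc1ccc(OCOC)c(Oc2ccc(CCCO)cc2)c1 | intermediate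
5 | 3-hydroxybenzyl alcohol | OCc1cccc(O)c1 | starting material
6 | (3-hydroxybenzyl)triphenylphosphonium bromide | Oc1cccc(C[P+](c2ccccc2)(c2ccccc2)c2ccccc2)c1.[Br-] | intermediate
7 | 3-[2-{3-[4-(3-hydroxypropyl)phenoxy]-4-(methoxymethoxy)phenyl}ethenyl]phenol (E/Z mixture) | OCCCc1ccc(Oc2cc(C=Cc3cccc(O)c3)ccc2OCOC)cc1 | intermediate
8 | 3-[2-{3-[4-(3-hydroxypropyl)phenoxy]-4-(methoxymethoxy)phenyl}ethyl]phenol | OCCCc1ccc(Oc2cc(CCc3cccc(O)c3)ccc2OCOC)cc1 | intermediate
9 | allyl acetoacetate | CC(=O)CC(=O)OCC=C | starting material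
10 | allyl 2-chloro-3-oxobutanoate (racemic) | CC(=O)C(Cl)C(=O)OCC=C | intermediate
11 | allyl 2-{3-[2-{3-[4-(3-hydroxypropyl)phenoxy]-4-(methoxymethoxy)phenyl}ethyl]phenoxy}-3-oxobutanoate (racemic) | CC(=O)C(Oc1cccc(CCc2ccc(OCOC)c(Oc3ccc(CCCO)cc3)c2)c1)C(=O)OCC=C | intermediate
12 | allyl 2-{3-[2-{4-(methoxymethoxy)-3-[4-(3-oxopropyl)phenoxy]phenyl}ethyl]phenoxy}-3-oxobutanoate (racemic) | CC(=O)C(Oc1cccc(CCc2ccc(OCOC)c(Oc3ccc(CCC=O)cc3)c2)c1)C(=O)OCC=C | intermediate
13 | allyl 2-{3-[2-{4-(methoxymethoxy)-3-[4-((E)-5-oxopent-3-enyl)phenoxy]phenyl}ethyl]phenoxy}-3-oxobutanoate (racemic) | CC(=O)C(Oc1cccc(CCc2ccc(OCOC)c(Oc3ccc(CC/C=C/C=O)cc3)c2)c1)C(=O)OCC=C | intermediate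
14 | 18-membered Michael adduct: quaternary C2 (acetyl, CO2allyl, ring C oxygen) bonded to C3H carrying CH2CHO and the CH2CH2–ring A chain (diastereomer mixture) | CC(=O)C1(C(=O)OCC=C)Oc2cccc(c2)CCc2ccc(OCOC)c(c2)Oc2ccc(cc2)CCC1CC=O | intermediate
15 | macrocyclic allyl 1-aryloxy-2-oxocyclohex-3-ene-1-carboxylate (ring D cyclohexenone fused to the 18-membered ring; racemic diastereomer mixture) | O=C1C=CCC2CCc3ccc(cc3)Oc3cc(ccc3OCOC)CCc3cccc(c3)OC12C(=O)OCC=C | intermediate
16 | ring B O-MOM macrocyclic phenol (ring D 2-aryloxy-3-alkylphenol) | Oc1cccc2CCc3ccc(cc3)Oc3cc(ccc3OCOC)CCc3cccc(c3)Oc12 | intermediate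
17 | ring B O-MOM marchantinquinone | O=C1C=CC(=O)C2=C1CCc1ccc(cc1)Oc1cc(ccc1OCOC)CCc1cccc(c1)O2 | intermediate
18 | marchantinquinone | O=C1C=CC(=O)C2=C1CCc1ccc(cc1)Oc1cc(ccc1O)CCc1cccc(c1)O2 | target

**Step count**

Total steps: 12. Longest linear sequence: 10 (steps 1, 2, 4, 5, 7, 8, 9, 10, 11, 12).

**Three steps most likely to fail**

Step 9 (macrocyclic Michael addition may be too slow at 2 mM or give oligomers). The fallback sets out from 8 and returns at 16; it closes the macrocycle first by a Horner–Wadsworth–Emmons reaction and builds ring D afterwards by a Diels–Alder reaction. Oxidation of 8 with SO3·pyridine/DMSO/Et3N gives 3-{4-[5-(3-hydroxyphenethyl)-2-(methoxymethoxy)phenoxy]phenyl}propanal F1. Rh2(OAc)4-catalysed O–H insertion of dimethyl (1-diazo-2-oxopropyl)phosphonate into its phenol gives the α-aryloxy-β-ketophosphonate aldehyde F2. LiCl/DBU in MeCN at 1 mM then closes the 18-membered ring as the macrocyclic 3-aryloxybut-3-en-2-one F3, and TBSOTf/Et3N converts its methyl ketone into the 2-silyloxydiene F4. Heating with phenyl vinyl sulfoxide in toluene at 110 °C gives the Diels–Alder sulfoxide adduct F5, which loses PhSOH in the flask to the silyloxycyclohexadiene F6. DDQ aromatises this to the aryl TBS ether F7, and TBAF frees phenol 16.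

Step 10 (the π-allyl-Pd enolate may be allylated or protonated instead of eliminating). The fallback sets out from 15 and returns at 16; it separates the two events. Pd(PPh3)4/morpholine in THF removes the allyl group and CO2 to give the macrocyclic 6-aryloxy-5-alkylcyclohex-2-enone F8, which DDQ in dioxane at 80 °C dehydrogenates to 16.

Step 11 (Fremy's salt may over-oxidise the electron-rich macrocycle or react sluggishly in aqueous medium). The fallback sets out from 16 and returns at 18, bypassing 17. PhI(OAc)2 (2.2 equiv) in MeOH at 0 °C gives the quinone mono(dimethyl ketal) F9 by oxidative dearomatisation; aqueous TFA then hydrolyses the ketal and the MOM group together to give 18.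

**Further compounds**

F1 | step 9 | 3-{4-[5-(3-hydroxyphenethyl)-2-(methoxymethoxy)phenoxy]phenyl}propanal | O=CCCc1ccc(Oc2cc(CCc3cccc(O)c3)ccc2OCOC)cc1
F2 | step 9 | dimethyl {1-[3-(2-{4-(methoxymethoxy)-3-[4-(3-oxopropyl)phenoxy]phenyl}ethyl)phenoxy]-2-oxopropyl}phosphonate | CC(=O)C(Oc1cccc(CCc2ccc(OCOC)c(Oc3ccc(CCC=O)cc3)c2)c1)P(=O)(OC)OC
F3 | step 9 | macrocyclic 3-aryloxybut-3-en-2-one (18-membered ring closed through the enone C=C, E/Z mixture) | CC(=O)C1=CCCc2ccc(cc2)Oc2cc(ccc2OCOC)CCc2cccc(c2)O1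
F4 | step 9 | macrocyclic 2-(tert-butyldimethylsilyloxy)-3-aryloxydiene | C=C(O[Si](C)(C)C(C)(C)C)C1=CCCc2ccc(cc2)Oc2cc(ccc2OCOC)CCc2cccc(c2)O1
F5 | step 9 | Diels–Alder adduct with phenyl vinyl sulfoxide (isomer mixture, sulfinyl group drawn at C4) | CC(C)(C)[Si](C)(C)OC1=C2Oc3cccc(c3)CCc3ccc(OCOC)c(c3)Oc3ccc(cc3)CCC2C(CC1)S(=O)c1ccccc1
F6 | step 9 | macrocyclic 1-silyloxycyclohexa-1,4-diene (or its C3=C4 isomer) | CC(C)(C)[Si](C)(C)OC1=C2Oc3cccc(c3)CCc3ccc(OCOC)c(c3)Oc3ccc(cc3)CCC2C=CC1
F7 | step 9 | TBS ether of phenol 16 | CC(C)(C)[Si](C)(C)Oc1cccc2CCc3ccc(cc3)Oc3cc(ccc3OCOC)CCc3cccc(c3)Oc12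
F8 | step 10 | macrocyclic 6-aryloxy-5-alkylcyclohex-2-enone (diastereomer mixture) | O=C1C=CCC2CCc3ccc(cc3)Oc3cc(ccc3OCOC)CCc3cccc(c3)OC12
F9 | step 11 | ring B O-MOM marchantinquinone 4,4-dimethyl monoketal | COC1(OC)C=CC(=O)C2=C1CCc1ccc(cc1)Oc1cc(ccc1OCOC)CCc1cccc(c1)O2
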